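## Retrosynthetic overview

1. Miyabenol A is read as four resveratrol units joined by three trans-2-(4-hydroxyphenyl)-3-aryl-2,3-dihydrobenzofurans, here called the inner furan ring (its C3 carries the 3,5-dihydroxyphenyl group), the middle furan ring and the outer furan ring (fused to the resorcinol ring that bears the styryl group). The last disconnections are the six silyl ethers and the bond from the styryl carbon to the terminal 4-hydroxyphenyl ring (Suzuki coupling of an (E)-vinyl iodide).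
2. Each furan ring is cut at O1–C2 and C3a–C3 into (E)-5-(2-iodovinyl)resorcinol (a ring carbon para to one OH plus the OH next to it) and a 4-styryl-4-hydroxycyclohexa-2,5-dienone (p-quinol). The C2 aryl ring is thus carried dearomatized and is aromatized by the ring-forming step itself.
3. Enabling feature: in every furan ring C2 bears a para-hydroxyphenyl ring, and the fused benzene ring is a resorcinol with C3a para to the C6 hydroxyl and ortho to O1. Ionisation of the quinol C4–OH therefore places positive charge on the styryl β-carbon (future C3), and re-aromatisation through a p-quinone methide makes the α-carbon (future C2) an acceptor for the phenol oxygen (future O1).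
4. Each quinol is made from the vinyl iodide of the preceding stage by lithium–iodine exchange and 1,2-addition to p-benzoquinone monoketal, so annulation, silylation and quinol formation are repeated.
5. Order of ring formation: inner furan ring (2R,3R, catalyst control), then middle furan ring (2S,3S), then outer furan ring (2R,3R, key step), each with aromatisation of one 4-hydroxyphenyl ring; the terminal 4-hydroxyphenyl ring is attached last.

Key step: step 11

Remarks on the chemistry: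
- TIPS = triisopropylsilyl. Compounds 1, 4 and 23 are taken as purchased.
- The N-triflylphosphoramide enantiomer is chosen in each annulation to favour the required furan ring, (2R,3R) in steps 5 and 11 and (2S,3S) in step 8.

## Route

Step 1
Reactants: 1 3,5-dihydroxybenzaldehyde
Product: 2 3,5-bis(triisopropylsilyloxy)benzaldehyde
Conditions: TIPSCl, imidazole, DMF, rt
Reagents that add atoms: triisopropylsilyl chloride, CC(C)[Si](Cl)(C(C)C)C(C)C
Why: Imidazole-promoted silyl ether formation masks both phenols as bulky ethers that should survive the organolithium and acid steps.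

Step 2
Reactants: 2 3,5-bis(triisopropylsilyloxy)benzaldehyde
Product: 3 (E)-1-(2-iodovinyl)-3,5-bis(triisopropylsilyloxy)benzene
Conditions: CHI3, CrCl2, THF, 0 °C to rt
Reagents that add atoms: iodoform, IC(I)I
Why: Takai olefination; the geminal dichromium species from CHI3 and CrCl2 adds to the aldehyde and eliminates to the (E)-vinyl iodide.

Step 3
Reactants: 3 (E)-1-(2-iodovinyl)-3,5-bis(triisopropylsilyloxy)benzene; 4 4,4-dimethoxycyclohexa-2,5-dien-1-one
Product: 6 4-[(E)-2-(3,5-bis(triisopropylsilyloxy)phenyl)vinyl]-4-hydroxycyclohexa-2,5-dien-1-one, via ketal carbinol 5 (not isolated)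
Conditions: t-BuLi (2 equiv), Et2O, −78 °C; then 4, THF, −78 °C; then aq. AcOH, THF, 0 °C to rt
Reagents that add atoms: water, O
Why: Lithium–iodine exchange with retention of alkene geometry, 1,2-addition of the alkenyllithium to the quinone monoketal and mild hydrolysis of the doubly allylic ketal should give the p-quinol, which has no stereocentre.

Step 4
Reactants: 3 (E)-1-(2-iodovinyl)-3,5-bis(triisopropylsilyloxy)benzene
Product: 7 (E)-5-(2-iodovinyl)benzene-1,3-diol
Conditions: TBAF, AcOH, THF, 0 °C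
Reagents that add atoms: none
Why: Fluoride-mediated cleavage of the aryl silyl ethers; acetic acid buffering keeps the vinyl iodide away from strong base.

Step 5
Reactants: 6 4-[(E)-2-(3,5-bis(triisopropylsilyloxy)phenyl)vinyl]-4-hydroxycyclohexa-2,5-dien-1-one; 7 (E)-5-(2-iodovinyl)benzene-1,3-diol
Product: 10 (2R,3R)-3-[3,5-bis(triisopropylsilyloxy)phenyl]-2-(4-hydroxyphenyl)-4-[(E)-2-iodovinyl]-2,3-dihydrobenzofuran-6-ol, via aryloxenium ion 8 (not isolated), via quinone methide 9 (not isolated)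
Conditions: 3,3'-bis(2,4,6-triisopropylphenyl)-1,1'-binaphthyl-2,2'-diyl N-triflylphosphoramide, (ArO)2P(O)NHSO2CF3 (10 mol%, whichever enantiomer gives the (2R,3R) ring), 7 (2 equiv), 4 Å MS, CH2Cl2/PhCF3, −40 to −10 °C
Reagents that add atoms: none
Why: Proposed new method: the chiral acid should ionise the doubly allylic tertiary OH of 6 to an aryloxenium ion with charge on the styryl β-carbon; its anion holds the resorcinol by a hydrogen bond and directs C4 (para to one OH) to one face of that carbon, setting C3; the neighbouring OH then closes onto the p-quinone methide (5-exo-trig, reversible, trans), setting C2 and aromatising the dienone; the closest known reaction types are chiral phosphoric acid-catalysed 1,6- and 1,8-additions of phenols to p-quinone methides formed in situ from p-hydroxybenzyl alcohols and the acid-promoted (3+2) coupling of quinone monoketals with nucleophilic alkenes.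

Step 6
Reactants: 10 (2R,3R)-3-[3,5-bis(triisopropylsilyloxy)phenyl]-2-(4-hydroxyphenyl)-4-[(E)-2-iodovinyl]-2,3-dihydrobenzofuran-6-ol
Product: 11 tetrakis-TIPS ether of 10 (6-OTIPS and 4-(TIPSO)phenyl at C2)
Conditions: TIPSCl, imidazole, DMF, rt
Reagents that add atoms: triisopropylsilyl chloride, CC(C)[Si](Cl)(C(C)C)C(C)C
Why: Silyl ether formation caps the two phenols freed in step 5 so that neither ring can act as a nucleophile or as an acid in the following steps.

Step 7
Reactants: 11 tetrakis-TIPS vinyl iodide; 4 4,4-dimethoxycyclohexa-2,5-dien-1-one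
Product: 13 4-hydroxy-4-{(E)-2-[(2R,3R)-3-[3,5-bis(triisopropylsilyloxy)phenyl]-6-(triisopropylsilyloxy)-2-[4-(triisopropylsilyloxy)phenyl]-2,3-dihydrobenzofuran-4-yl]vinyl}cyclohexa-2,5-dien-1-one, via ketal carbinol 12 (not isolated)
Conditions: t-BuLi (2 equiv), Et2O, −78 °C; then 4, THF, −78 °C; then aq. AcOH, THF, 0 °C to rt
Reagents that add atoms: water, O
Why: Same sequence as step 3; lithium–iodine exchange at −78 °C should be faster than deprotonation of the benzylic C–H bonds, so the two stereocentres stay untouched.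

Step 8
Reactants: 13 quinol of the first furan stage; 7 (E)-5-(2-iodovinyl)benzene-1,3-diol
Product: 16 (2S,3S)-2-(4-hydroxyphenyl)-4-[(E)-2-iodovinyl]-3-[(2R,3R)-3-[3,5-bis(triisopropylsilyloxy)phenyl]-6-(triisopropylsilyloxy)-2-[4-(triisopropylsilyloxy)phenyl]-2,3-dihydrobenzofuran-4-yl]-2,3-dihydrobenzofuran-6-ol, via aryloxenium ion 14 (not isolated), via quinone methide 15 (not isolated)
Conditions: 3,3'-bis(2,4,6-triisopropylphenyl)-1,1'-binaphthyl-2,2'-diyl N-triflylphosphoramide, (ArO)2P(O)NHSO2CF3 (10 mol%, the enantiomer matched to 13), 7 (2 equiv), 4 Å MS, CH2Cl2/PhCF3, −40 to −10 °C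
Reagents that add atoms: none
Why: Proposed new method: same ionisation, vinylogous Friedel–Crafts attack and 5-exo-trig oxa-1,6-addition as in step 5 (closest known types as named there); the cationic carbon lies in the plane of the existing benzofuran, whose 3-aryl group covers one face, so the resorcinol should add anti to it (giving 3S), the enantiomer of the acid being chosen to reinforce this, and the reversible ring closure gives the trans C2.

Step 9
Reactants: 16 bis-furan vinyl iodide diol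
Product: 17 hexakis-TIPS ether of 16
Conditions: TIPSCl, imidazole, DMF, rt
Reagents that add atoms: triisopropylsilyl chloride, CC(C)[Si](Cl)(C(C)C)C(C)C
Why: Silyl ether formation on the two new phenols, as in step 6.

Step 10
Reactants: 17 hexakis-TIPS bis-furan vinyl iodide; 4 4,4-dimethoxycyclohexa-2,5-dien-1-one
Product: 19 p-quinol of the bis-furan stage (4-hydroxy-4-[(E)-2-arylvinyl]cyclohexa-2,5-dien-1-one in which the aryl group is C4 of the (2S,3S) furan unit of 17), via ketal carbinol 18 (not isolated)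
Conditions: t-BuLi (2 equiv), Et2O, −78 °C; then 4, THF, −78 °C; then aq. AcOH, THF, 0 °C to rt
Reagents that add atoms: water, O
Why: Lithium–iodine exchange, 1,2-addition to the quinone monoketal and ketal hydrolysis as in steps 3 and 7, leaving the four stereocentres untouched.

Step 11
Reactants: 19 p-quinol of the bis-furan stage; 7 (E)-5-(2-iodovinyl)benzene-1,3-diol
Product: 22 tris-furan vinyl iodide (new (2R,3R)-2-(4-hydroxyphenyl)-4-[(E)-2-iodovinyl]-2,3-dihydrobenzofuran-6-ol whose C3 carries C4 of the (2S,3S) furan unit), via aryloxenium ion 20 (not isolated), via quinone methide 21 (not isolated)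
Conditions: 3,3'-bis(2,4,6-triisopropylphenyl)-1,1'-binaphthyl-2,2'-diyl N-triflylphosphoramide, (ArO)2P(O)NHSO2CF3 (10 mol%, the enantiomer matched to 19), 7 (2 equiv), 4 Å MS, CH2Cl2/PhCF3, −40 to −10 °C
Reagents that add atoms: none
Why: Proposed new method: the acid should ionise the tertiary, doubly allylic C4–OH of the dienone to an aryloxenium ion whose charge sits on the styryl β-carbon, and C4 of resorcinol 7 attacks there in a vinylogous Friedel–Crafts alkylation (C3a–C3 bond), giving a p-quinone methide. The closest known reaction types are chiral phosphoric acid-catalysed 1,6- and 1,8-additions of phenols to p-quinone methides generated from p-hydroxybenzyl alcohols and the acid-promoted (3+2) coupling of quinone monoketals with alkenes. The furan ring then closes by 5-exo-trig oxa-1,6-addition of the neighbouring phenol OH onto the quinone methide carbon (O1–C2 bond), which aromatises the dienone to the 4-hydroxyphenyl ring. C3 is set by attack anti to the 3-aryl group of the adjacent (2S,3S) furan ring, which shields one face of the ring-coplanar cation, with the enantiomer of the anion chosen to reinforce it; C2 is set trans to C3 by the reversible, thermodynamically controlled ring closure. The step needs attack at the β-carbon and not at the dienone ring carbons, secured by the benzylic terminus of the extended cation, which leads to the conjugated quinone methide. It also needs attack at the resorcinol carbon para to an OH (the two such carbons of 7 are equivalent and only they have an adjacent OH and a para OH), C- over O-alkylation (O-alkylation is reversible under acid), and silence of all other rings, secured by their bulky TIPS ethers and by the excess of 7.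

Step 12
Reactants: 22 tris-furan vinyl iodide; 23 4-hydroxyphenylboronic acid
Product: 24 hexakis-O-TIPS miyabenol A (free OH on the terminal 4-hydroxyphenyl ring, on C6 of the outer furan unit and on the 4-hydroxyphenyl group at C2 of the outer furan unit)
Conditions: Pd(PPh3)4 (5 mol%), K2CO3, THF/H2O, 55 °C
Reagents that add atoms: none
Why: Suzuki–Miyaura coupling of the (E)-vinyl iodide with retention of alkene geometry installs the terminal 4-hydroxyphenyl ring; free phenols are tolerated and no stereocentre is touched.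

Step 13
Reactants: 24 hexakis-O-TIPS miyabenol A
Product: 25 miyabenol A
Conditions: TBAF, AcOH, THF, 0 °C to rt
Reagents that add atoms: none
Why: Fluoride cleaves the six aryl silyl ethers; buffering limits phenoxide-induced opening of the furan rings, which in any case re-closes to the trans isomers.

## Compound list

1 | 3,5-dihydroxybenzaldehyde | O=Cc1cc(O)cc(O)c1 | starting material
2 | 3,5-bis(triisopropylsilyloxy)benzaldehyde | O=Cc1cc(O[Si](C(C)C)(C(C)C)C(C)C)cc(O[Si](C(C)C)(C(C)C)C(C)C)c1 | intermediate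
3 | (E)-1-(2-iodovinyl)-3,5-bis(triisopropylsilyloxy)benzene | I/C=C/c1cc(O[Si](C(C)C)(C(C)C)C(C)C)cc(O[Si](C(C)C)(C(C)C)C(C)C)c1 | intermediate
4 | 4,4-dimethoxycyclohexa-2,5-dien-1-one (p-benzoquinone monoketal) | COC1(OC)C=CC(=O)C=C1 | starting material
5 | 1-[(E)-2-(3,5-bis(triisopropylsilyloxy)phenyl)vinyl]-4,4-dimethoxycyclohexa-2,5-dien-1-ol (ketal carbinol, not isolated) | COC1(OC)C=CC(O)(/C=C/c2cc(O[Si](C(C)C)(C(C)C)C(C)C)cc(O[Si](C(C)C)(C(C)C)C(C)C)c2)C=C1 | intermediate
6 | 4-[(E)-2-(3,5-bis(triisopropylsilyloxy)phenyl)vinyl]-4-hydroxycyclohexa-2,5-dien-1-one | O=C1C=CC(O)(/C=C/c2cc(O[Si](C(C)C)(C(C)C)C(C)C)cc(O[Si](C(C)C)(C(C)C)C(C)C)c2)C=C1 | intermediate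
7 | (E)-5-(2-iodovinyl)benzene-1,3-diol | Oc1cc(O)cc(/C=C/I)c1 | intermediate
8 | aryloxenium ion from 6, drawn as the β-carbocation of the quinone methide (ion pair with the catalyst anion, not isolated) | O=C1C=CC(=C[CH+]c2cc(O[Si](C(C)C)(C(C)C)C(C)C)cc(O[Si](C(C)C)(C(C)C)C(C)C)c2)C=C1 | intermediate
9 | p-quinone methide carrying the 2,4-dihydroxy-6-[(E)-2-iodovinyl]phenyl group at the new stereocentre (not isolated) | O=C1C=CC(=C[C@H](c2cc(O[Si](C(C)C)(C(C)C)C(C)C)cc(O[Si](C(C)C)(C(C)C)C(C)C)c2)c2c(O)cc(O)cc2/C=C/I)C=C1 | intermediate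
10 | (2R,3R)-3-[3,5-bis(triisopropylsilyloxy)phenyl]-2-(4-hydroxyphenyl)-4-[(E)-2-iodovinyl]-2,3-dihydrobenzofuran-6-ol | I/C=C/c1cc(O)cc2c1[C@@H](c1cc(O[Si](C(C)C)(C(C)C)C(C)C)cc(O[Si](C(C)C)(C(C)C)C(C)C)c1)[C@H](c1ccc(O)cc1)O2 | intermediate
11 | (2R,3R)-3-[3,5-bis(triisopropylsilyloxy)phenyl]-4-[(E)-2-iodovinyl]-6-(triisopropylsilyloxy)-2-[4-(triisopropylsilyloxy)phenyl]-2,3-dihydrobenzofuran | I/C=C/c1cc(O[Si](C(C)C)(C(C)C)C(C)C)cc2c1[C@@H](c1cc(O[Si](C(C)C)(C(C)C)C(C)C)cc(O[Si](C(C)C)(C(C)C)C(C)C)c1)[C@H](c1ccc(O[Si](C(C)C)(C(C)C)C(C)C)cc1)O2 | intermediate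
12 | ketal carbinol from 11 and 4 (1-[(E)-2-arylvinyl]-4,4-dimethoxycyclohexa-2,5-dien-1-ol, aryl = C4 of the furan unit of 11, not isolated) | COC1(OC)C=CC(O)(/C=C/c2cc(O[Si](C(C)C)(C(C)C)C(C)C)cc3c2[C@@H](c2cc(O[Si](C(C)C)(C(C)C)C(C)C)cc(O[Si](C(C)C)(C(C)C)C(C)C)c2)[C@H](c2ccc(O[Si](C(C)C)(C(C)C)C(C)C)cc2)O3)C=C1 | intermediate
13 | 4-hydroxy-4-{(E)-2-[(2R,3R)-3-[3,5-bis(triisopropylsilyloxy)phenyl]-6-(triisopropylsilyloxy)-2-[4-(triisopropylsilyloxy)phenyl]-2,3-dihydrobenzofuran-4-yl]vinyl}cyclohexa-2,5-dien-1-one | O=C1C=CC(O)(/C=C/c2cc(O[Si](C(C)C)(C(C)C)C(C)C)cc3c2[C@@H](c2cc(O[Si](C(C)C)(C(C)C)C(C)C)cc(O[Si](C(C)C)(C(C)C)C(C)C)c2)[C@H](c2ccc(O[Si](C(C)C)(C(C)C)C(C)C)cc2)O3)C=C1 | intermediate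
14 | aryloxenium ion from 13, drawn as the β-carbocation (not isolated) | O=C1C=CC(=C[CH+]c2cc(O[Si](C(C)C)(C(C)C)C(C)C)cc3c2[C@@H](c2cc(O[Si](C(C)C)(C(C)C)C(C)C)cc(O[Si](C(C)C)(C(C)C)C(C)C)c2)[C@H](c2ccc(O[Si](C(C)C)(C(C)C)C(C)C)cc2)O3)C=C1 | intermediate
15 | p-quinone methide from 14 and 7 (not isolated) | O=C1C=CC(=C[C@@H](c2cc(O[Si](C(C)C)(C(C)C)C(C)C)cc3c2[C@@H](c2cc(O[Si](C(C)C)(C(C)C)C(C)C)cc(O[Si](C(C)C)(C(C)C)C(C)C)c2)[C@H](c2ccc(O[Si](C(C)C)(C(C)C)C(C)C)cc2)O3)c2c(O)cc(O)cc2/C=C/I)C=C1 | intermediate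
16 | (2S,3S)-2-(4-hydroxyphenyl)-4-[(E)-2-iodovinyl]-3-[(2R,3R)-3-[3,5-bis(triisopropylsilyloxy)phenyl]-6-(triisopropylsilyloxy)-2-[4-(triisopropylsilyloxy)phenyl]-2,3-dihydrobenzofuran-4-yl]-2,3-dihydrobenzofuran-6-ol | I/C=C/c1cc(O)cc2c1[C@H](c1cc(O[Si](C(C)C)(C(C)C)C(C)C)cc3c1[C@@H](c1cc(O[Si](C(C)C)(C(C)C)C(C)C)cc(O[Si](C(C)C)(C(C)C)C(C)C)c1)[C@H](c1ccc(O[Si](C(C)C)(C(C)C)C(C)C)cc1)O3)[C@@H](c1ccc(O)cc1)O2 | intermediate
17 | hexakis-TIPS ether of 16 (6-OTIPS and 4-(TIPSO)phenyl on the (2S,3S) ring) | I/C=C/c1cc(O[Si](C(C)C)(C(C)C)C(C)C)cc2c1[C@H](c1cc(O[Si](C(C)C)(C(C)C)C(C)C)cc3c1[C@@H](c1cc(O[Si](C(C)C)(C(C)C)C(C)C)cc(O[Si](C(C)C)(C(C)C)C(C)C)c1)[C@H](c1ccc(O[Si](C(C)C)(C(C)C)C(C)C)cc1)O3)[C@@H](c1ccc(O[Si](C(C)C)(C(C)C)C(C)C)cc1)O2 | intermediate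
18 | ketal carbinol from 17 and 4 (not isolated) | COC1(OC)C=CC(O)(/C=C/c2cc(O[Si](C(C)C)(C(C)C)C(C)C)cc3c2[C@H](c2cc(O[Si](C(C)C)(C(C)C)C(C)C)cc4c2[C@@H](c2cc(O[Si](C(C)C)(C(C)C)C(C)C)cc(O[Si](C(C)C)(C(C)C)C(C)C)c2)[C@H](c2ccc(O[Si](C(C)C)(C(C)C)C(C)C)cc2)O4)[C@@H](c2ccc(O[Si](C(C)C)(C(C)C)C(C)C)cc2)O3)C=C1 | intermediate
19 | p-quinol of the bis-furan stage (4-hydroxy-4-[(E)-2-arylvinyl]cyclohexa-2,5-dien-1-one, aryl = C4 of the (2S,3S) furan unit of 17) | O=C1C=CC(O)(/C=C/c2cc(O[Si](C(C)C)(C(C)C)C(C)C)cc3c2[C@H](c2cc(O[Si](C(C)C)(C(C)C)C(C)C)cc4c2[C@@H](c2cc(O[Si](C(C)C)(C(C)C)C(C)C)cc(O[Si](C(C)C)(C(C)C)C(C)C)c2)[C@H](c2ccc(O[Si](C(C)C)(C(C)C)C(C)C)cc2)O4)[C@@H](c2ccc(O[Si](C(C)C)(C(C)C)C(C)C)cc2)O3)C=C1 | intermediate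
20 | aryloxenium ion from 19, drawn as the β-carbocation (not isolated) | O=C1C=CC(=C[CH+]c2cc(O[Si](C(C)C)(C(C)C)C(C)C)cc3c2[C@H](c2cc(O[Si](C(C)C)(C(C)C)C(C)C)cc4c2[C@@H](c2cc(O[Si](C(C)C)(C(C)C)C(C)C)cc(O[Si](C(C)C)(C(C)C)C(C)C)c2)[C@H](c2ccc(O[Si](C(C)C)(C(C)C)C(C)C)cc2)O4)[C@@H](c2ccc(O[Si](C(C)C)(C(C)C)C(C)C)cc2)O3)C=C1 | intermediate
21 | p-quinone methide from 20 and 7 (not isolated) | O=C1C=CC(=C[C@H](c2cc(O[Si](C(C)C)(C(C)C)C(C)C)cc3c2[C@H](c2cc(O[Si](C(C)C)(C(C)C)C(C)C)cc4c2[C@@H](c2cc(O[Si](C(C)C)(C(C)C)C(C)C)cc(O[Si](C(C)C)(C(C)C)C(C)C)c2)[C@H](c2ccc(O[Si](C(C)C)(C(C)C)C(C)C)cc2)O4)[C@@H](c2ccc(O[Si](C(C)C)(C(C)C)C(C)C)cc2)O3)c2c(O)cc(O)cc2/C=C/I)C=C1 | intermediate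
22 | tris-furan vinyl iodide: (2R,3R)-2-(4-hydroxyphenyl)-4-[(E)-2-iodovinyl]-2,3-dihydrobenzofuran-6-ol whose C3 carries C4 of the (2S,3S)-6-(TIPSO)-2-[4-(TIPSO)phenyl] furan unit, whose C3 in turn carries C4 of the (2R,3R) furan unit of 11 | I/C=C/c1cc(O)cc2c1[C@@H](c1cc(O[Si](C(C)C)(C(C)C)C(C)C)cc3c1[C@H](c1cc(O[Si](C(C)C)(C(C)C)C(C)C)cc4c1[C@@H](c1cc(O[Si](C(C)C)(C(C)C)C(C)C)cc(O[Si](C(C)C)(C(C)C)C(C)C)c1)[C@H](c1ccc(O[Si](C(C)C)(C(C)C)C(C)C)cc1)O4)[C@@H](c1ccc(O[Si](C(C)C)(C(C)C)C(C)C)cc1)O3)[C@H](c1ccc(O)cc1)O2 | intermediate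
23 | 4-hydroxyphenylboronic acid | OB(O)c1ccc(O)cc1 | starting material
24 | hexakis-O-TIPS miyabenol A (22 with iodine replaced by 4-hydroxyphenyl) | Oc1ccc(/C=C/c2cc(O)cc3c2[C@@H](c2cc(O[Si](C(C)C)(C(C)C)C(C)C)cc4c2[C@H](c2cc(O[Si](C(C)C)(C(C)C)C(C)C)cc5c2[C@@H](c2cc(O[Si](C(C)C)(C(C)C)C(C)C)cc(O[Si](C(C)C)(C(C)C)C(C)C)c2)[C@H](c2ccc(O[Si](C(C)C)(C(C)C)C(C)C)cc2)O5)[C@@H](c2ccc(O[Si](C(C)C)(C(C)C)C(C)C)cc2)O4)[C@H](c2ccc(O)cc2)O3)cc1 | intermediate
25 | miyabenol A | Oc1ccc(/C=C/c2cc(O)cc3c2[C@@H](c2cc(O)cc4c2[C@H](c2cc(O)cc5c2[C@@H](c2cc(O)cc(O)c2)[C@H](c2ccc(O)cc2)O5)[C@@H](c2ccc(O)cc2)O4)[C@H](c2ccc(O)cc2)O3)cc1 | target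

## Step count and risks

Total step count: 13. Longest linear sequence: 12 steps (steps 1–3 and 5–13, from 3,5-dihydroxybenzaldehyde).

Steps most likely to fail:

**Step 11 (Proposed new method, key step).** What may go wrong: intramolecular Friedel–Crafts capture of the cationic carbon by the neighbouring 3-aryl ring, attack of the resorcinol through the carbon between its two hydroxyl groups, or insufficient facial selectivity at the crowded cation. Fallback (oxidative radical coupling of unprotected phenols in place of the cationic annulation): it sets out from 17. Suzuki–Miyaura coupling of 17 with 23 (Pd(PPh3)4, K2CO3) should give the hexakis-O-TIPS trimeric 4-hydroxystilbene F1, and TBAF/AcOH should give the free trimeric stilbene of the miyabenol C type F2. Oxidative cross-coupling of F2 with resveratrol (Oc1ccc(/C=C/c2cc(O)cc(O)c2)cc1) by FeCl3·6H2O in acetone–water, the known 8–10' coupling mode of 4-hydroxystilbenes, should give the target after chromatographic separation from homo-dimers and diastereomers. It comes back to the route at 25.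

**Step 8 (Proposed new method).** What may go wrong: slow ionisation of the hindered quinol so that 1,2-shift of the styryl group (quinol rearrangement) takes over, or weak catalyst and substrate control eroding facial selectivity. Fallback (oxidative generation of the electrophile from a phenol, substrate control only): it sets out from 11. Suzuki–Miyaura coupling of 11 with 23 should give the tetrakis-O-TIPS 4-hydroxystilbene F3. Oxidative cross-coupling of F3 with an excess of 7 by FeCl3·6H2O in acetone–water, the conditions known for the resveratrol to ε-viniferin coupling, should give 16 after chromatographic removal of diastereomers. It comes back to the route at 16.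

**Step 5 (Proposed new method).** What may go wrong: low enantioselectivity because the reacting carbon is remote from the ion-pairing site, or competing attack at the dienone carbon next to the carbonyl. Fallback (racemic oxidative coupling followed by resolution in place of asymmetric catalysis): it sets out from 3 and 7. Suzuki–Miyaura coupling of 3 with 23 should give 4-[(E)-3,5-bis(triisopropylsilyloxy)styryl]phenol F4. Oxidative cross-coupling of F4 with 7 by FeCl3·6H2O in acetone–water should give 10 as the trans racemate together with its (2S,3S)-enantiomer F5, and preparative chromatography on a chiral stationary phase separates the two. It comes back to the route at 10.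

Further compounds
F1 | step 11 | hexakis-O-TIPS trimeric 4-hydroxystilbene (17 with iodine replaced by 4-hydroxyphenyl) | Oc1ccc(/C=C/c2cc(O[Si](C(C)C)(C(C)C)C(C)C)cc3c2[C@H](c2cc(O[Si](C(C)C)(C(C)C)C(C)C)cc4c2[C@@H](c2cc(O[Si](C(C)C)(C(C)C)C(C)C)cc(O[Si](C(C)C)(C(C)C)C(C)C)c2)[C@H](c2ccc(O[Si](C(C)C)(C(C)C)C(C)C)cc2)O4)[C@@H](c2ccc(O[Si](C(C)C)(C(C)C)C(C)C)cc2)O3)cc1
F2 | step 11 | free trimeric stilbene of the miyabenol C type | Oc1ccc(/C=C/c2cc(O)cc3c2[C@H](c2cc(O)cc4c2[C@@H](c2cc(O)cc(O)c2)[C@H](c2ccc(O)cc2)O4)[C@@H](c2ccc(O)cc2)O3)cc1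
F3 | step 8 | 4-{(E)-2-[(2R,3R)-3-[3,5-bis(triisopropylsilyloxy)phenyl]-6-(triisopropylsilyloxy)-2-[4-(triisopropylsilyloxy)phenyl]-2,3-dihydrobenzofuran-4-yl]vinyl}phenol | Oc1ccc(/C=C/c2cc(O[Si](C(C)C)(C(C)C)C(C)C)cc3c2[C@@H](c2cc(O[Si](C(C)C)(C(C)C)C(C)C)cc(O[Si](C(C)C)(C(C)C)C(C)C)c2)[C@H](c2ccc(O[Si](C(C)C)(C(C)C)C(C)C)cc2)O3)cc1
F4 | step 5 | 4-[(E)-3,5-bis(triisopropylsilyloxy)styryl]phenol | Oc1ccc(/C=C/c2cc(O[Si](C(C)C)(C(C)C)C(C)C)cc(O[Si](C(C)C)(C(C)C)C(C)C)c2)cc1
F5 | step 5 | (2S,3S)-3-[3,5-bis(triisopropylsilyloxy)phenyl]-2-(4-hydroxyphenyl)-4-[(E)-2-iodovinyl]-2,3-dihydrobenzofuran-6-ol (enantiomer of 10) | I/C=C/c1cc(O)cc2c1[C@H](c1cc(O[Si](C(C)C)(C(C)C)C(C)C)cc(O[Si](C(C)C)(C(C)C)C(C)C)c1)[C@@H](c1ccc(O)cc1)O2
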